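Ring B holds its tetrasubstituted C8=C9 alkene directly across from the C5–C6 bond that carries the acetoxy group. At the C5=C6 enol-ether level ring B is therefore a 1,4-cyclohexadiene, the retron of an alkyne Diels–Alder reaction. Everything rests on cutting C7–C8 and C9–C10. In one operation a chiral boron Lewis acid joins but-2-ynal to a ring A diene: ring B closes, quaternary C10 is set as one enantiomer, and the C6 oxygen, the Δ8(9) alkene, the C8 methyl and the C11 handle arrive in place. The precursor is the 2-silyloxydiene C7=C6(OTBS)–C5=C10 made from β-cyclocitral. C5 and C6 follow by substrate control; a B-alkyl Suzuki coupling adds the butenolide.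

Key step: step 5

Conventions: labdane numbering is used throughout (C17 = methyl on C8, C18/C19 = methyls on C4, C20 = methyl on C10), and β is the face of C20. The target is a trans-decalin with 5α-H, axial 6β-OAc and 10β-CH3, which is (5S,6R,10S). C13 of the chain is C4 of a furan-2(5H)-one.

Assumption: the sense of induction in step 5 follows the usual binding model of cationic oxazaborolidines with aldehydes (boron on the formyl oxygen, a formyl C–H···O contact, one phenyl under the π system), with ring A of the diene on the formyl-hydrogen side. The route is written for the enantiomer of the prolinol-derived catalyst that delivers 10β-CH3. The pair is untested, so the configuration must be verified on the first material; both catalyst antipodes are commercial.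

Design notes:
- **Silyl group.** TBS is kept on purpose. In the s-cis diene it is the oxygen atom that sits between the two C4 methyls, whatever the silyl group, and silicon can turn toward C7. A smaller silyl group would not relieve this contact, and it would invite silyl transfer (aldol pathway) and protodesilylation by the acidic catalyst.
- **Order of events.** The aldehyde is methylenated before the enol ether is opened. A free C6 ketone next to C7H2–C8=C9–CHO would be a vinylogous 1,3-dicarbonyl and would enolise at once.
- **C5.** This centre is set by kinetic protonation only. Base equilibration is avoided because C7–H is more acidic than C5–H and would pull the Δ8(9) alkene into conjugation.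

Step 1
Reactants: 1 β-cyclocitral
Product: 2 1-(2,6,6-trimethylcyclohex-1-en-1-yl)ethan-1-ol (racemic carbinol)
Conditions: MeMgBr, Et2O, 0 °C → rt; aqueous quench
Reagents that add atoms: methylmagnesium bromide, C[Mg]Br
Why: Grignard 1,2-addition to a hindered enal without α-hydrogens is routine, and the new carbinol centre is racemic and is erased in step 2.

Step 2
Reactants: 2 1-(2,6,6-trimethylcyclohex-1-en-1-yl)ethan-1-ol
Product: 3 1-(2,6,6-trimethylcyclohex-1-en-1-yl)ethan-1-one
Conditions: Dess–Martin periodinane, CH2Cl2, 0 °C → rt
Reagents that add atoms: none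
Why: Dess–Martin oxidation turns the crowded secondary allylic alcohol into the ketone under near-neutral conditions that leave the tetrasubstituted alkene where it is.

Step 3
Reactants: 3 1-(2,6,6-trimethylcyclohex-1-en-1-yl)ethan-1-one
Product: 5 tert-butyldimethyl{[1-(2,6,6-trimethylcyclohex-1-en-1-yl)ethenyl]oxy}silane, via lithium enolate 4 (not isolated)
Conditions: LDA (commercial solution), THF, −78 °C; TBSCl, DMPU, −78 °C → rt; distillation or Et3N-deactivated silica
Reagents that add atoms: tert-butyldimethylsilyl chloride, CC(C)(C)[Si](C)(C)Cl; lithium diisopropylamide, [Li+].CC(C)[N-]C(C)C (its lithium is held only in 4)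
Why: Kinetic deprotonation of an enone with LDA removes an α′ proton of the acetyl methyl rather than a γ proton (the twisted carbonyl barely acidifies the γ positions), and O-silylation of the cross-conjugated enolate gives the 2-silyloxydiene.

Step 4
Reactants: 6 but-2-yn-1-ol
Product: 7 but-2-ynal
Conditions: activated MnO2, CH2Cl2, rt; filtration, careful concentration, solution assayed and used directly
Reagents that add atoms: none
Why: Activated MnO2 oxidises propargylic alcohols to ynals without over-oxidation, and simple filtration avoids isolating the volatile, polymerisable aldehyde neat.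

Step 5
Reactants: 5 tert-butyldimethyl{[1-(2,6,6-trimethylcyclohex-1-en-1-yl)ethenyl]oxy}silane; 7 but-2-ynal
Product: 8 (10S)-6-(tert-butyldimethylsilyloxy)drima-5,8-dien-11-al (C5=C6 silyl enol ether, C8=C9 enal with CHO on C9 and CH3 on C8, 10β-CH3)
Conditions: 3,3-diphenyl-1-(o-tolyl)tetrahydropyrrolo[1,2-c][1,3,2]oxazaborole (20 mol %, whichever enantiomer gives the (10S)-adduct), Tf2NH (18 mol %), CH2Cl2, −78 °C; 7 (1.5 equiv); slow addition of 5; −78 → −30 °C; Et3N quench
Reagents that add atoms: none
Why: Proposed new method: the N-protonated oxazaborolidine binds the formyl oxygen of 7 and lowers the LUMO of the alkyne π bond conjugated with C=O, so that 5 can add in a single but unsymmetrical [4π+2π] event in which the enol-ether terminus C7 bonds early to the methyl-bearing alkyne carbon (C8) and the crowded C10 closes late onto the formyl-bearing carbon (C9). The closest known reaction types are chiral boron Lewis acid-catalysed Diels–Alder additions of acetylenic aldehydes to cyclopentadiene, the same cationic catalysts with simple 2-silyloxybutadienes, and thermal additions of acetylenic esters to 1-vinyl-2,6,6-trimethylcyclohexene; what is untested is their combination on a twisted diene with a fully substituted terminus. Ring B closes as a six-membered 1,4-cyclohexadiene by intermolecular cycloaddition, suprafacial on both partners, through the C7–C8 and C9–C10 bonds. Quaternary C10, the only new stereocentre, is under catalyst control: a phenyl group of the catalyst covers one side of the bound ynal and ring A is expected to lie on the formyl-hydrogen side, away from boron and its counter-ion, so that only one face of C5=C10 reaches C9, and both elements are needed because C8 and C9 stay sp2 and keep no record of an endo or exo approach. The step needs para regiochemistry, secured by the silyloxy group on C6 and the alkyl groups on C10, which together place the largest HOMO coefficient on C7 to match the large LUMO coefficient on the ynal β-carbon, and it needs cycloaddition to outrun Mukaiyama aldol attack on the formyl carbon, which the transfer-resistant TBS group and the slim, rod-shaped dienophile favour.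

Step 6
Reactants: 8 (10S)-6-(tert-butyldimethylsilyloxy)drima-5,8-dien-11-al
Product: 9 (10R)-6-(tert-butyldimethylsilyloxy)-13,14,15,16-tetranorlabda-5,8,11-triene (vinyl group on C9; same spatial arrangement at C10, the descriptor changes only through CIP ranking)
Conditions: Ph3PCH3Br, KHMDS, THF, 0 °C; then 8, −78 °C → rt; Et3N-deactivated silica
Reagents that add atoms: methyltriphenylphosphonium bromide, [Br-].C[P+](c1ccccc1)(c1ccccc1)c1ccccc1
Why: Wittig methylenation with the non-stabilised ylide is faster than γ-deprotonation, has its direct analogy in the methylenation of β-cyclocitral, and touches neither the silyl enol ether nor C10.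

Step 7
Reactants: 9 (10R)-6-(tert-butyldimethylsilyloxy)-13,14,15,16-tetranorlabda-5,8,11-triene
Product: 10 (5S,10S)-13,14,15,16-tetranorlabda-8,11-dien-6-one (trans-fused, 5α-H)
Conditions: TBAF, AcOH (excess over fluoride), THF, −20 → 0 °C; neutral work-up, used without delay
Reagents that add atoms: none
Why: Fluoride-induced cleavage of the silyl enol ether frees the C5=C6 enolate, which the buffer acid protonates at once at C5 from the α face because the axial C20 and C4β methyls roof the β face, so the trans fusion (also the more stable one) is set kinetically while the cold, weakly acidic medium avoids enolisation toward C7.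

Step 8
Reactants: 10 (5S,10S)-13,14,15,16-tetranorlabda-8,11-dien-6-one
Product: 11 (5S,6R,10S)-13,14,15,16-tetranorlabda-8,11-dien-6-ol (axial 6β-OH)
Conditions: LiAlH4, Et2O, −78 → 0 °C; Rochelle salt work-up
Reagents that add atoms: none
Why: Hydride reduction under steric approach control delivers hydrogen to C6 from the α face, since the syn-axial C20 and C4β methyls close the β face, giving the axial 6β-alcohol, and fast addition at low temperature outruns enolisation.

Step 9
Reactants: 11 (5S,6R,10S)-13,14,15,16-tetranorlabda-8,11-dien-6-ol
Product: 12 (5S,6R,10S)-13,14,15,16-tetranorlabda-8,11-dien-6-yl acetate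
Conditions: Ac2O, DMAP (cat.), pyridine, 50 °C
Reagents that add atoms: acetic anhydride, CC(=O)OC(C)=O
Why: DMAP-catalysed acylation puts the small acetyl group on the hindered axial hydroxyl with retention at C6, because only the O–H bond is broken.

Step 10
Reactants: 12 (5S,6R,10S)-13,14,15,16-tetranorlabda-8,11-dien-6-yl acetate; 13 4-bromofuran-2(5H)-one
Product: 15 (5S,6R,10S)-6-acetoxylabda-8,13-dien-15,16-olide (target), via B-alkyl-9-BBN borane 14 (not isolated)
Conditions: 9-BBN, THF, 0 °C → rt; then 13, Pd(dppf)Cl2 (5 mol %), AsPh3 (10 mol %), Cs2CO3, DMF–THF–H2O, rt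
Reagents that add atoms: 9-borabicyclo[3.3.1]nonane, [H]B1C2CCCC1CCC2 (its boron cage is held only in 14; it leaves one hydrogen on C11 of 15)
Why: 9-BBN adds anti-Markovnikov to the only accessible alkene (the monosubstituted vinyl group, the tetrasubstituted C8=C9 being inert), and the primary borane then undergoes B-alkyl Suzuki–Miyaura coupling with the vinylogous acyl bromide under mild carbonate conditions that spare the homoallylic acetate and the butenolide.

Compound list
1 | β-cyclocitral (2,6,6-trimethylcyclohex-1-ene-1-carbaldehyde) | CC1=C(C=O)C(C)(C)CCC1 | starting material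
2 | 1-(2,6,6-trimethylcyclohex-1-en-1-yl)ethan-1-ol, racemic | CC(O)C1=C(C)CCCC1(C)C | intermediate
3 | 1-(2,6,6-trimethylcyclohex-1-en-1-yl)ethan-1-one | CC(=O)C1=C(C)CCCC1(C)C | intermediate
4 | lithium 1-(2,6,6-trimethylcyclohex-1-en-1-yl)ethen-1-olate (not isolated) | [Li+].[O-]C(=C)C1=C(C)CCCC1(C)C | intermediate
5 | tert-butyldimethyl{[1-(2,6,6-trimethylcyclohex-1-en-1-yl)ethenyl]oxy}silane | C=C(O[Si](C)(C)C(C)(C)C)C1=C(C)CCCC1(C)C | intermediate
6 | but-2-yn-1-ol | CC#CCO | starting material
7 | but-2-ynal | CC#CC=O | intermediate
8 | (10S)-6-(tert-butyldimethylsilyloxy)drima-5,8-dien-11-al | CC1=C(C=O)[C@@]2(C)CCCC(C)(C)C2=C(O[Si](C)(C)C(C)(C)C)C1 | intermediate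
9 | (10R)-6-(tert-butyldimethylsilyloxy)-13,14,15,16-tetranorlabda-5,8,11-triene | CC1=C(C=C)[C@@]2(C)CCCC(C)(C)C2=C(O[Si](C)(C)C(C)(C)C)C1 | intermediate
10 | (5S,10S)-13,14,15,16-tetranorlabda-8,11-dien-6-one | O=C1CC(C)=C(C=C)[C@@]2(C)CCCC(C)(C)[C@H]12 | intermediate
11 | (5S,6R,10S)-13,14,15,16-tetranorlabda-8,11-dien-6-ol | O[C@@H]1CC(C)=C(C=C)[C@@]2(C)CCCC(C)(C)[C@H]12 | intermediate
12 | (5S,6R,10S)-13,14,15,16-tetranorlabda-8,11-dien-6-yl acetate | CC(=O)O[C@@H]1CC(C)=C(C=C)[C@@]2(C)CCCC(C)(C)[C@H]12 | intermediate
13 | 4-bromofuran-2(5H)-one | O=C1C=C(Br)CO1 | starting material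
14 | (5S,6R,10S)-12-(9-borabicyclo[3.3.1]nonan-9-yl)-13,14,15,16-tetranorlabd-8-en-6-yl acetate (not isolated) | CC(=O)O[C@@H]1CC(C)=C(CCB2C3CCCC2CCC3)[C@@]2(C)CCCC(C)(C)[C@H]12 | intermediate
15 | (5S,6R,10S)-6-acetoxylabda-8,13-dien-15,16-olide, CNP0128495.1 | CC(=O)O[C@@H]1CC(C)=C(CCC2=CC(=O)OC2)[C@@]2(C)CCCC(C)(C)[C@H]12 | target

Total step count: 10. Longest linear sequence: 9 (steps 1, 2, 3, 5, 6, 7, 8, 9, 10).

Steps most likely to fail

Step 5.
- **What may go wrong.** The s-cis form of the diene may be too thinly populated for the cycloaddition to proceed at low temperature. C7 may attack the formyl carbon in an aldol sense, or the acidic catalyst may strip the silyl group. A stepwise course with bond rotation before ring closure, or a mixed endo/exo approach, would erode facial selectivity at C10.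
- **Fallback, from 5 and 7 back to 11, known chemistry only.** The two components are heated without any Lewis acid (toluene, BHT, sealed tube, 110 °C). This is the established thermal mode for acetylenic dienophiles with 1-vinyl-2,6,6-trimethylcyclohexenes, and it has no aldol channel. It should give the racemic adduct F1. The conditions of steps 6, 7 and 8 carry this through the racemic triene F2 and the racemic trans-ketone F3 to the racemic 6β-alcohol F4. Classical resolution follows. Addition to (R)-1-(1-naphthyl)ethyl isocyanate (DMAP, toluene, 80 °C; the sp carbon is small enough for the axial hydroxyl) gives the (5S,6R,10S)-carbamate F5 and the (5R,6S,10R)-carbamate F6. These are diastereomers and are separated by chromatography or crystallisation. LiAlH4 (THF, reflux) releases 11 from F5.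

Step 7.
- **What may go wrong.** Protonation at C5 may occur from the wrong face. Enolisation toward C7 may be followed by drift of the Δ8(9) alkene into conjugation with the ketone.
- **Fallback, from 9 back to 10.** Control is switched from purely kinetic to thermodynamic and then kinetic. Compound 9 is hydrolysed and fully equilibrated (1 M HCl, THF; then NaOMe, MeOH, rt) to the conjugated trans-fused dienone F7. Here the 5α-H is fixed as the more stable ring fusion, and the ethylidene geometry does not matter. KOt-Bu (t-BuOH–THF) converts it into the linear potassium trienolate F8. Inverse quench into cold aqueous acetic acid protonates the α-carbon C7, which is the classical deconjugation used for steroidal 4,6-dien-3-ones. This gives 10, which is reduced at once as in step 8.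

Step 10.
- **What may go wrong.** The base may attack the bromobutenolide (substitution at C4 or ring opening). Transmetalation from the borane may be slow, leaving time for β-hydride elimination or protodeboronation.
- **Fallback, from 14 back to 15.** The boron route is replaced by a base-free zinc route. Borane 14 is oxidised (NaBO3·4H2O, THF–H2O, rt) to the primary alcohol F9. This is converted (I2, PPh3, imidazole, CH2Cl2) into the primary iodide F10. Zinc insertion (Zn dust, LiCl, THF, 40 °C, tolerant of the acetate) gives the alkylzinc iodide F11. Negishi coupling with 13 (Pd(dppf)Cl2, THF, rt) under neutral conditions gives 15.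

Further compounds
F1 | step 5 | racemic 6-(tert-butyldimethylsilyloxy)drima-5,8-dien-11-al | CC1=C(C=O)C2(C)CCCC(C)(C)C2=C(O[Si](C)(C)C(C)(C)C)C1
F2 | step 5 | racemic 6-(tert-butyldimethylsilyloxy)-13,14,15,16-tetranorlabda-5,8,11-triene | CC1=C(C=C)C2(C)CCCC(C)(C)C2=C(O[Si](C)(C)C(C)(C)C)C1
F3 | step 5 | racemic trans-fused 13,14,15,16-tetranorlabda-8,11-dien-6-one (10 and its mirror image, 1:1) | O=C1CC(C)=C(C=C)[C@@]2(C)CCCC(C)(C)[C@H]12.O=C1CC(C)=C(C=C)[C@]2(C)CCCC(C)(C)[C@@H]12
F4 | step 5 | racemic 13,14,15,16-tetranorlabda-8,11-dien-6β-ol (11 and its mirror image, 1:1) | O[C@@H]1CC(C)=C(C=C)[C@@]2(C)CCCC(C)(C)[C@H]12.O[C@H]1CC(C)=C(C=C)[C@]2(C)CCCC(C)(C)[C@@H]12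
F5 | step 5 | (5S,6R,10S)-13,14,15,16-tetranorlabda-8,11-dien-6-yl N-[(R)-1-(naphthalen-1-yl)ethyl]carbamate | C[C@@H](NC(=O)O[C@@H]1CC(C)=C(C=C)[C@@]2(C)CCCC(C)(C)[C@H]12)c1cccc2ccccc12
F6 | step 5 | (5R,6S,10R)-13,14,15,16-tetranorlabda-8,11-dien-6-yl N-[(R)-1-(naphthalen-1-yl)ethyl]carbamate | C[C@@H](NC(=O)O[C@H]1CC(C)=C(C=C)[C@]2(C)CCCC(C)(C)[C@@H]12)c1cccc2ccccc12
F7 | step 7 | (5S,10S)-13,14,15,16-tetranorlabda-7,9(11)-dien-6-one (either ethylidene geometry) | O=C1C=C(C)C(=CC)[C@@]2(C)CCCC(C)(C)[C@H]12
F8 | step 7 | potassium (5S,10S)-13,14,15,16-tetranorlabda-6,8,11-trien-6-olate | [K+].[O-]C1=CC(C)=C(C=C)[C@@]2(C)CCCC(C)(C)[C@H]12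
F9 | step 10 | (5S,6R,10S)-12-hydroxy-13,14,15,16-tetranorlabd-8-en-6-yl acetate | CC(=O)O[C@@H]1CC(C)=C(CCO)[C@@]2(C)CCCC(C)(C)[C@H]12
F10 | step 10 | (5S,6R,10S)-12-iodo-13,14,15,16-tetranorlabd-8-en-6-yl acetate | CC(=O)O[C@@H]1CC(C)=C(CCI)[C@@]2(C)CCCC(C)(C)[C@H]12
F11 | step 10 | [(5S,6R,10S)-6-acetoxy-13,14,15,16-tetranorlabd-8-en-12-yl]zinc iodide | CC(=O)O[C@@H]1CC(C)=C(CC[Zn]I)[C@@]2(C)CCCC(C)(C)[C@H]12
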